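**Retrosynthetic overview**

1. Premarineosin A ⇐ tricyclic ether 18 + 4-methoxy-2,2'-bipyrrole 21. Acid-promoted C–C coupling, dehydrogenation and spiro-N,O-ketalization move the ether oxygen from the ring C methine carbon to the α-carbon of ring B, so the oxane and the spiro centre are formed last.
2. 18 ⇐ diene 16 by ring-closing metathesis and hydrogenation (the 12-membered ansa ring, closed after the oxolane).
3. Oxolane 15 ⇐ selenide 14 by a 5-exo radical cyclization with allyl transfer. The ring closure forms the bond between the oxane CH2 and the chain-bearing ring CH; the allyl transfer starts the ansa chain.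
4. 14 ⇐ pyrrolylallyl carbonate 12 (ring C, from pyrrole) + selenohydrin 2 (from (S)-propylene oxide) by iridium-catalysed allylic etherification; 21 ⇐ pyrrole + 4-methoxy-3-pyrrolin-2-one.
5. Enabling feature: in the oxane (O, CHMe, CH2, CH-chain, CH-ring C, spiro C) the CH that carries ring C is a pyrrol-2-ylcarbinyl carbon next to the spiro carbon. The oxygen can therefore sit on that CH first, as a temporary oxolane (O, CHMe, CH2, CH-chain, CH-ring C). This makes the CH2–CH bond the closing bond of a 3-oxahex-5-enyl radical, and the temporary C–O bond can later ionize as an azafulvenium ion.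

Key step: step 9

Assumption: the iridium/phosphoramidite catalyst is taken to show, for the pyrrol-2-ylallyl carbonate, the sense of induction known for cinnamyl carbonates; the (Sa,S,S) ligand is written for the (S) ether, and its enantiomer would be used if the sense were opposite.

**Route**

Step 1
Reactants: 1 (S)-2-methyloxirane
Product: 2 (2S)-1-(phenylselanyl)propan-2-ol
Conditions: (PhSe)2, NaBH4, EtOH, 0 °C; then 1, 0 °C to rt
Reagents that add atoms: diphenyl diselenide, c1ccccc1[Se][Se]c1ccccc1
Why: Benzeneselenolate opens the epoxide by SN2 attack at the unsubstituted carbon (epoxide ring opening), so the oxygen-bearing stereocenter of the chiral-pool epoxide is not touched.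

Step 2
Reactants: 3 1H-pyrrole; 4 pent-4-enoyl chloride
Product: 6 1-(1H-pyrrol-2-yl)pent-4-en-1-one, via pyrrol-1-ylmagnesium bromide 5 (not isolated)
Conditions: EtMgBr, Et2O, 0 °C to rt; then 4, toluene, 0 °C; aq. NH4Cl
Reagents that add atoms: none
Why: The ambident pyrrolyl Grignard reagent is acylated at C2 by the acid chloride (C-acylation of pyrrolylmagnesium halides).

Step 3
Reactants: 6 1-(1H-pyrrol-2-yl)pent-4-en-1-one
Product: 7 2-(pent-4-en-1-yl)-1H-pyrrole
Conditions: NaBH4, i-PrOH, reflux
Reagents that add atoms: none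
Why: NaBH4 in boiling 2-propanol reduces a 2-acylpyrrole through the carbinol and its azafulvene to the 2-alkylpyrrole (reductive deoxygenation), and the isolated alkene is inert.

Step 4
Reactants: 7 2-(pent-4-en-1-yl)-1H-pyrrole
Product: 9 (2E)-3-[5-(pent-4-en-1-yl)-1H-pyrrol-2-yl]prop-2-enal, via iminium salt 8 (not isolated)
Conditions: 3-(dimethylamino)acrolein, POCl3, CH2Cl2, −20 °C to rt; then aq. NaOH
Reagents that add atoms: 3-(dimethylamino)prop-2-enal, CN(C)/C=C/C=O; water, O
Why: The vinylogous Vilsmeier–Haack reagent attacks the free α-position of the 2-alkylpyrrole, and hydrolysis of the iminium ion gives the conjugated (E)-enal.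

Step 5
Reactants: 9 (2E)-3-[5-(pent-4-en-1-yl)-1H-pyrrol-2-yl]prop-2-enal
Product: 10 (2E)-3-[1-(4-methylbenzenesulfonyl)-5-(pent-4-en-1-yl)-1H-pyrrol-2-yl]prop-2-enal
Conditions: TsCl, Et3N, DMAP (cat.), CH2Cl2, rt
Reagents that add atoms: 4-methylbenzenesulfonyl chloride, Cc1ccc(cc1)S(Cl)(=O)=O
Why: The acidic N–H of the acceptor-substituted pyrrole is sulfonylated (N-sulfonylation), and the sulfonyl group later keeps the pyrrolylcarbinyl derivatives from ionizing to azafulvenes.

Step 6
Reactants: 10 (2E)-3-[1-(4-methylbenzenesulfonyl)-5-(pent-4-en-1-yl)-1H-pyrrol-2-yl]prop-2-enal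
Product: 11 (2E)-3-[1-(4-methylbenzenesulfonyl)-5-(pent-4-en-1-yl)-1H-pyrrol-2-yl]prop-2-en-1-ol
Conditions: NaBH4, CeCl3·7H2O, MeOH, −20 °C
Reagents that add atoms: none
Why: Luche reduction delivers hydride 1,2 to the enal and leaves the alkenes and the sulfonamide intact.

Step 7
Reactants: 11 (2E)-3-[1-(4-methylbenzenesulfonyl)-5-(pent-4-en-1-yl)-1H-pyrrol-2-yl]prop-2-en-1-ol
Product: 12 methyl (2E)-3-[1-(4-methylbenzenesulfonyl)-5-(pent-4-en-1-yl)-1H-pyrrol-2-yl]prop-2-en-1-yl carbonate
Conditions: ClCO2Me, pyridine, CH2Cl2, 0 °C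
Reagents that add atoms: methyl chloroformate, COC(=O)Cl
Why: Acylation of the primary allylic alcohol gives the linear carbonate needed as leaving group for allylic substitution.

Step 8
Reactants: 12 methyl (2E)-3-[1-(4-methylbenzenesulfonyl)-5-(pent-4-en-1-yl)-1H-pyrrol-2-yl]prop-2-en-1-yl carbonate; 2 (2S)-1-(phenylselanyl)propan-2-ol
Product: 14 2-[(1S)-1-{[(2S)-1-(phenylselanyl)propan-2-yl]oxy}prop-2-en-1-yl]-1-(4-methylbenzenesulfonyl)-5-(pent-4-en-1-yl)-1H-pyrrole, via copper alkoxide 13 (not isolated)
Conditions: 2, CuI, LiN(SiMe3)2, THF, 0 °C; then 12, [Ir(cod)Cl]2 (2 mol %), (Sa,S,S)-O,O'-(1,1'-binaphthalene-2,2'-diyl) N,N-bis(1-phenylethyl)phosphoramidite (4 mol %), THF, rt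
Reagents that add atoms: none
Why: Iridium-catalysed allylic etherification with a monovalent copper alkoxide is branched-selective, the new C–O stereocenter is set by the chiral ligand (catalyst control), and the stereocenter of 2 is not involved.

Step 9
Reactants: 14 2-[(1S)-1-{[(2S)-1-(phenylselanyl)propan-2-yl]oxy}prop-2-en-1-yl]-1-(4-methylbenzenesulfonyl)-5-(pent-4-en-1-yl)-1H-pyrrole
Product: 15 2-[(2S,3S,5S)-3-(but-3-en-1-yl)-5-methyloxolan-2-yl]-1-(4-methylbenzenesulfonyl)-5-(pent-4-en-1-yl)-1H-pyrrole
Conditions: allyltributylstannane (4 equiv), AIBN (0.2 equiv, in portions), benzene (0.03 M), 80 °C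
Reagents that add atoms: allyltributylstannane, C=CC[Sn](CCCC)(CCCC)CCCC
Why: The tributyltin radical abstracts the phenylselanyl group to give a primary β-alkoxyalkyl radical (a 2,4-disubstituted 3-oxahex-5-enyl radical) that adds to the inner carbon of the vinyl group, forming the ring CH2–CH bond and the oxolane; the new primary radical then takes an allyl group from the stannane (SH2'), which makes the first C–C bond of the ansa chain, installs the alkene for the later metathesis and returns the tin radical to the chain. The closest known reaction type is the Ueno–Stork haloether radical cyclization run in tandem with a Keck allylation, here with the radical precursor on the alkoxy arm of an allylic ether. The only ring closed is the oxolane, in the 5-exo-trig mode, which is preferred over 6-endo closure on stereoelectronic grounds and is accelerated by the oxygen in the chain. The new stereocenter (the chain-bearing ring carbon) is set in the chair-like transition state in which the pyrrolyl group on the allylic carbon and the methyl group next to oxygen are both pseudo-equatorial, so the new CH2 group ends trans to both; this is the matched case because step 8 placed these two groups cis on the future ring. The step needs cyclization to outrun direct allylation of the first radical, and the cyclized radical must not attack the sulfonylpyrrole or the distant pentenyl group: the unimolecular 5-exo closure is orders of magnitude faster than bimolecular allyl transfer at this concentration, the trans arrangement holds the cyclized radical away from the pyrrole, and the pentenyl alkene is unactivated and too far away for ring formation. The sulfonyl group on nitrogen keeps the pyrrolylcarbinyl ether from ionizing at 80 °C, and minor diastereomers would be removed by chromatography.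

Step 10
Reactants: 15 2-[(2S,3S,5S)-3-(but-3-en-1-yl)-5-methyloxolan-2-yl]-1-(4-methylbenzenesulfonyl)-5-(pent-4-en-1-yl)-1H-pyrrole
Product: 16 2-[(2S,3S,5S)-3-(but-3-en-1-yl)-5-methyloxolan-2-yl]-5-(pent-4-en-1-yl)-1H-pyrrole
Conditions: KOH, MeOH–THF, 65 °C
Reagents that add atoms: none
Why: Hydroxide cleaves the N–S bond of the sulfonylpyrrole (sulfonamide hydrolysis), and none of the three stereocenters is acidic or ionizable under base.

Step 11
Reactants: 16 2-[(2S,3S,5S)-3-(but-3-en-1-yl)-5-methyloxolan-2-yl]-5-(pent-4-en-1-yl)-1H-pyrrole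
Product: 17 macrocyclic alkene: (2S,3S,5S)-5-methyloxolane whose C2 is bonded to C2 of a 1H-pyrrole and whose C3 is joined to pyrrole C5 by a hept-3-ene-1,7-diyl chain (12-membered ansa ring, trans-fused, E/Z mixture)
Conditions: second-generation Grubbs catalyst RuCl2(=CHPh)(H2IMes)(PCy3) (10 mol %), CH2Cl2 (1 mM), 40 °C
Reagents that add atoms: none
Why: Ring-closing metathesis of two monosubstituted alkenes under high dilution closes the ansa ring of the [9](2,5)pyrrolophane at a site remote from the stereocenters, and the alkene geometry is irrelevant because it is hydrogenated next.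

Step 12
Reactants: 17 macrocyclic alkene
Product: 18 tricyclic ether: (2S,3S,5S)-5-methyloxolane whose C2 is bonded to C2 of a 1H-pyrrole and whose C3 is joined to pyrrole C5 by a heptane-1,7-diyl chain
Conditions: H2 (3 atm), RhCl(PPh3)3 (5 mol %), benzene–EtOH, rt
Reagents that add atoms: none
Why: Homogeneous hydrogenation saturates the disubstituted alkene without hydrogenolysis of the pyrrolylcarbinyl C–O bond or reduction of the pyrrole.

Step 13
Reactants: 19 4-methoxy-1,5-dihydro-2H-pyrrol-2-one; 3 1H-pyrrole
Product: 21 4-methoxy-1H,1'H-2,2'-bipyrrole, via imidoyl triflate 20 (not isolated)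
Conditions: Tf2O, CH2Cl2, 0 °C; then 3 (5 equiv), 0 °C to rt; aq. NaHCO3
Reagents that add atoms: none
Why: The lactam is activated as its O-triflyl imidate (Vilsmeier-type amide activation), pyrrole attacks through C2, and loss of triflic acid with tautomerization gives the aromatic bipyrrole with its α-position next to the methoxy group free.

Step 14
Reactants: 18 tricyclic ether; 21 4-methoxy-1H,1'H-2,2'-bipyrrole
Product: 24 premarineosin A, via dipyrromethane 22 (not isolated), via prodiginine 23 (not isolated)
Conditions: 21 (1.1 equiv), camphorsulfonic acid (0.2 equiv), CH2Cl2, −20 to 0 °C; then DDQ (1.0 equiv), 0 °C to rt; aq. NaHCO3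
Reagents that add atoms: none
Why: The acid ionizes the pyrrol-2-ylcarbinyl ether of 18 to an azafulvenium ion that alkylates the free α-carbon next to the methoxy group of 21 (Friedel–Crafts dipyrromethane synthesis), DDQ dehydrogenates the dipyrromethane to the strained ansa-prodiginine (dipyrrin formation), and the tautomer protonated at the bridging carbon (a 2-azaallyl cation of ring B, stabilized by ring A and the methoxy group) is trapped 6-exo by the released secondary hydroxyl, the behaviour known for hydroxyl-tethered ansa-prodiginines, so that the two new stereocenters should settle reversibly under acid with ring C trans to the chain, the C–N bond axial (anomeric effect) and the bulkier methoxyalkene carbon kept away from the axial methyl group.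

**Compound list**

1 | (S)-2-methyloxirane | C[C@H]1CO1 | starting material
2 | (2S)-1-(phenylselanyl)propan-2-ol | C[C@H](O)C[Se]c1ccccc1 | intermediate
3 | 1H-pyrrole | c1cc[nH]c1 | starting material
4 | pent-4-enoyl chloride | C=CCCC(=O)Cl | starting material
5 | pyrrol-1-ylmagnesium bromide | Br[Mg]n1cccc1 | intermediate (not isolated)
6 | 1-(1H-pyrrol-2-yl)pent-4-en-1-one | C=CCCC(=O)c1ccc[nH]1 | intermediate
7 | 2-(pent-4-en-1-yl)-1H-pyrrole | C=CCCCc1ccc[nH]1 | intermediate
8 | (2E)-N,N-dimethyl-3-[5-(pent-4-en-1-yl)-1H-pyrrol-2-yl]prop-2-en-1-iminium dichlorophosphate | C=CCCCc1ccc(/C=C/C=[N+](C)C)[nH]1.[O-]P(Cl)(Cl)=O | intermediate (not isolated)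
9 | (2E)-3-[5-(pent-4-en-1-yl)-1H-pyrrol-2-yl]prop-2-enal | C=CCCCc1ccc(/C=C/C=O)[nH]1 | intermediate
10 | (2E)-3-[1-(4-methylbenzenesulfonyl)-5-(pent-4-en-1-yl)-1H-pyrrol-2-yl]prop-2-enal | C=CCCCc1ccc(/C=C/C=O)n1S(=O)(=O)c1ccc(C)cc1 | intermediate
11 | (2E)-3-[1-(4-methylbenzenesulfonyl)-5-(pent-4-en-1-yl)-1H-pyrrol-2-yl]prop-2-en-1-ol | C=CCCCc1ccc(/C=C/CO)n1S(=O)(=O)c1ccc(C)cc1 | intermediate
12 | methyl (2E)-3-[1-(4-methylbenzenesulfonyl)-5-(pent-4-en-1-yl)-1H-pyrrol-2-yl]prop-2-en-1-yl carbonate | C=CCCCc1ccc(/C=C/COC(=O)OC)n1S(=O)(=O)c1ccc(C)cc1 | intermediate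
13 | copper (2S)-1-(phenylselanyl)propan-2-olate (monovalent copper alkoxide of 2) | C[C@H](O[Cu])C[Se]c1ccccc1 | intermediate (not isolated)
14 | 2-[(1S)-1-{[(2S)-1-(phenylselanyl)propan-2-yl]oxy}prop-2-en-1-yl]-1-(4-methylbenzenesulfonyl)-5-(pent-4-en-1-yl)-1H-pyrrole | C=CCCCc1ccc(n1S(=O)(=O)c1ccc(C)cc1)[C@H](C=C)O[C@@H](C)C[Se]c1ccccc1 | intermediate
15 | 2-[(2S,3S,5S)-3-(but-3-en-1-yl)-5-methyloxolan-2-yl]-1-(4-methylbenzenesulfonyl)-5-(pent-4-en-1-yl)-1H-pyrrole | C=CCCCc1ccc(n1S(=O)(=O)c1ccc(C)cc1)[C@H]1O[C@@H](C)C[C@@H]1CCC=C | intermediate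
16 | 2-[(2S,3S,5S)-3-(but-3-en-1-yl)-5-methyloxolan-2-yl]-5-(pent-4-en-1-yl)-1H-pyrrole | C=CCCCc1ccc([nH]1)[C@H]1O[C@@H](C)C[C@@H]1CCC=C | intermediate
17 | macrocyclic alkene: (2S,3S,5S)-5-methyloxolane, C2 bonded to pyrrole C2, C3 joined to pyrrole C5 by hept-3-ene-1,7-diyl (E/Z mixture) | C[C@H]1C[C@@H]2CCC=CCCCc3ccc([nH]3)[C@H]2O1 | intermediate
18 | tricyclic ether: (2S,3S,5S)-5-methyloxolane, C2 bonded to pyrrole C2, C3 joined to pyrrole C5 by heptane-1,7-diyl | C[C@H]1C[C@@H]2CCCCCCCc3ccc([nH]3)[C@H]2O1 | intermediate
19 | 4-methoxy-1,5-dihydro-2H-pyrrol-2-one | COC1=CC(=O)NC1 | starting material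
20 | 3-methoxy-2H-pyrrol-5-yl trifluoromethanesulfonate | COC1=CC(OS(=O)(=O)C(F)(F)F)=NC1 | intermediate (not isolated)
21 | 4-methoxy-1H,1'H-2,2'-bipyrrole | COc1c[nH]c(-c2ccc[nH]2)c1 | intermediate
22 | dipyrromethane: 12-membered 2,5-pyrrolophane (ring C) whose pyrrole-bound ring CH carries the 4-methoxy-2,2'-bipyrrol-5-yl group and whose neighbouring (S) ring carbon carries an (S)-2-hydroxypropyl group; bridging CH of undefined configuration | COc1cc(-c2ccc[nH]2)[nH]c1C1c2ccc(CCCCCCC[C@H]1C[C@H](C)O)[nH]2 | intermediate (not isolated)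
23 | ansa-prodiginine: the dipyrrin formed from 22 by loss of two hydrogens, with the (S) ring carbon and its (S)-2-hydroxypropyl group unchanged | COC1=CC(c2ccc[nH]2)=NC1=C1c2ccc(CCCCCCC[C@H]1C[C@H](C)O)[nH]2 | intermediate (not isolated)
24 | premarineosin A | COC1=CC(c2ccc[nH]2)=N[C@]12O[C@@H](C)C[C@@H]1CCCCCCCc3ccc([nH]3)[C@H]12 | target

**Step count and risks**

Total step count: 14. Longest linear sequence: 12 steps (steps 2 to 12 and step 14, from pyrrole).

Steps most likely to fail:

Step 14. DDQ may oxidize the electron-rich bipyrrole units instead of the dipyrromethane, and the azafulvenium ion may lose the proton on the neighbouring chain-bearing carbon before C–C bond formation, which would epimerize that carbon. Fallback: starting from 18, the single pyrrolic methine is oxidized first (DDQ, THF–H2O, 0 °C) to the macrocyclic hydroxy ketone F1, which exists in equilibrium with its lactol. F1 is then condensed with 21 under acid (HCl in MeOH, 0 °C to rt), as in the usual synthesis of dipyrrins from 2-acylpyrroles. This returns to the route at prodiginine 23, which closes to 24 as in step 14, and no oxidant meets the bipyrrole.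

Step 8. The sulfonyl group next to the allyl terminus may erode branched selectivity and catalyst control, and the selenide may inhibit the catalyst. Fallback: starting from allylic alcohol 11, Sharpless asymmetric epoxidation (Ti(OiPr)4, L-(+)-diethyl tartrate, t-BuOOH, 4 Å molecular sieves, CH2Cl2, −20 °C) gives the epoxy alcohol F2. Ti(OiPr)4-mediated opening by alcohol 2 at the pyrrolyl-bearing carbon, with inversion, gives the diol ether F3. Corey–Winter olefination through the cyclic thiocarbonate F4 (1,1'-thiocarbonyldiimidazole, toluene, 80 °C; then P(OMe)3, 110 °C) turns the diol into the vinyl group and returns to the route at 14.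

Step 9. Facial discrimination in the ring closure may be insufficient, or the uncyclized radical may be captured by the stannane. Fallback: the same oxolane is built by ionic chemistry, starting from pyrrole 7. Commercial (5S)-5-methyloxolan-2-one F5 is alkylated through its lithium enolate (LiN(iPr)2, THF, −78 °C; 4-bromobut-1-ene, DMPU) trans to the methyl group to give lactone F6. Reduction and acetylation (iBu2AlH, CH2Cl2, −78 °C; then Ac2O, pyridine, DMAP) give the lactol acetate F7. Its oxocarbenium ion (BF3·OEt2, CH2Cl2, −78 °C) is attacked by the free α-position of 7 anti to the neighbouring butenyl group (Friedel–Crafts arylation of a lactol acetate), which returns to the route at 16.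

**Further compounds**

F1 | step 14 | 12-membered 2-acyl-2,5-pyrrolophane ketone: ketone carbon on pyrrole C2, (S) α-carbon bearing an (S)-2-hydroxypropyl group and joined to pyrrole C5 by heptane-1,7-diyl | C[C@H](O)C[C@@H]1CCCCCCCc2ccc([nH]2)C1=O
F2 | step 8 | {(2S,3S)-3-[1-(4-methylbenzenesulfonyl)-5-(pent-4-en-1-yl)-1H-pyrrol-2-yl]oxiran-2-yl}methanol | OC[C@@H]1O[C@H]1c1ccc(CCCC=C)n1S(=O)(=O)c1ccc(C)cc1
F3 | step 8 | (2S,3R)-3-[1-(4-methylbenzenesulfonyl)-5-(pent-4-en-1-yl)-1H-pyrrol-2-yl]-3-{[(2S)-1-(phenylselanyl)propan-2-yl]oxy}propane-1,2-diol | OC[C@H](O)[C@H](O[C@@H](C)C[Se]c1ccccc1)c1ccc(CCCC=C)n1S(=O)(=O)c1ccc(C)cc1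
F4 | step 8 | (4S)-4-[(R)-[1-(4-methylbenzenesulfonyl)-5-(pent-4-en-1-yl)-1H-pyrrol-2-yl]{[(2S)-1-(phenylselanyl)propan-2-yl]oxy}methyl]-1,3-dioxolane-2-thione | S=C1OC[C@@H]([C@H](O[C@@H](C)C[Se]c2ccccc2)c2ccc(CCCC=C)n2S(=O)(=O)c2ccc(C)cc2)O1
F5 | step 9 | (5S)-5-methyloxolan-2-one | C[C@H]1CCC(=O)O1
F6 | step 9 | (3S,5S)-3-(but-3-en-1-yl)-5-methyloxolan-2-one | C[C@H]1C[C@H](CCC=C)C(=O)O1
F7 | step 9 | (3S,5S)-3-(but-3-en-1-yl)-5-methyloxolan-2-yl acetate (anomeric mixture) | C[C@H]1C[C@H](CCC=C)C(OC(C)=O)O1
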